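**Retrosynthetic overview**
- Last step: the three enyne triple bonds (C4–C5, C8–C9, C14–C15) are reduced to the Z-alkenes. The 22-membered lactone is the only ring made; it is closed at C7–C8 by intramolecular Sonogashira coupling (the arene is bought).
- C10–C11 (with the C11 carbinol) comes from a phosphoric-acid-catalysed allenylboration; C13–C14 from a Sonogashira coupling with (Z)-3-iodo-2-methylacrolein.
- The ester C1–O21 and the C23 carbinol are made together by Evans–Tishchenko coupling of a β-hydroxy aryl ketone with a chloro-enynal.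
- C21–C22 comes from a new catalyst-controlled anti Mukaiyama aldol; C19–C20 from a silylium-catalysed acetaldehyde aldol.
- C16 comes from organocatalytic transfer hydrogenation of geranial; its CHO becomes the C14–C15 alkyne and its prenyl end becomes the C19 aldehyde.

Assumption: locants follow the macrolide numbering C1 (lactone carbonyl) to C23 (benzylic carbinol), and the target is taken exactly as drawn (2E,4Z,6Z,8Z,12Z,14Z; 11S,16R,19S,21S,22R,23R).

**Step 1**
Reactants: 1 geranial
Product: 2 (R)-citronellal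
Conditions: morpholinium salt of (R)-TRIP phosphoric acid (20 mol%, enantiomer chosen to give R), Hantzsch ester (1.1 equiv), dioxane, 50 °C
Reagents that add atoms: none
Why: Iminium-ion organocatalytic transfer hydrogenation with a chiral phosphate counteranion delivers hydride from the Hantzsch ester to one face of C3 of the enal and sets C16 (R), while the isolated trisubstituted alkene is not activated.

**Step 2**
Reactants: 2 (R)-citronellal
Product: 4 (R)-3,7-dimethyloct-6-en-1-yne, via alkenyl nonaflate 3 (not isolated)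
Conditions: NfF (C4F9SO2F, 1.2 equiv), phosphazene base P2-Et (2.5 equiv), DMF, −20 °C to rt
Reagents that add atoms: none
Why: One-pot enol nonaflation and β-elimination turns the enolisable aldehyde into the alkyne with the same carbon count, and the C16 stereocenter is not part of the reacting C–H/C–O pair.

**Step 3**
Reactants: 4 (R)-3,7-dimethyloct-6-en-1-yne
Product: 6 (R)-4-methylhex-5-ynal, via ozonide 5 (not isolated)
Conditions: O3, CH2Cl2, −78 °C (Sudan Red 7B endpoint); then Me2S, −78 °C to rt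
Reagents that add atoms: ozone, [O-][O+]=O
Why: Chemoselective ozonolysis with reductive work-up, since the electron-rich trisubstituted alkene reacts with ozone far faster than the terminal alkyne.

**Step 4**
Reactants: 6 (R)-4-methylhex-5-ynal; 7 tert-butyldimethyl(vinyloxy)silane
Product: 8 (3S,6R)-3-[(tert-butyldimethylsilyl)oxy]-6-methyloct-7-ynal
Conditions: chiral imidodiphosphorimidate Brønsted acid (IDPi, 1 mol%, enantiomer chosen to give 3S), 7 (2 equiv), pentane, −40 °C
Reagents that add atoms: none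
Why: Organocatalytic silylium-type Mukaiyama aldol (single aldolization of an acetaldehyde enolsilane) inside the confined chiral anion sets C19 (S) by catalyst control (C16 is remote) and delivers the aldol already as its TBS ether.

**Step 5**
Reactants: 9 3'-hydroxypropiophenone
Product: 10 (Z)-triethyl[(1-{3-[(triethylsilyl)oxy]phenyl}prop-1-en-1-yl)oxy]silane
Conditions: TESOTf (2.3 equiv), Et3N (3 equiv), CH2Cl2, 0 °C to rt
Reagents that add atoms: triethylsilyl trifluoromethanesulfonate, CC[Si](CC)(CC)OS(=O)(=O)C(F)(F)F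
Why: Soft enolisation/silylation protects the phenol and gives the favoured (Z)-enol silane of the aryl ethyl ketone in one operation.

**Step 6**
Reactants: 8 (3S,6R)-3-[(tert-butyldimethylsilyl)oxy]-6-methyloct-7-ynal; 10 (Z)-triethyl[(1-{3-[(triethylsilyl)oxy]phenyl}prop-1-en-1-yl)oxy]silane
Product: 12 (2S,3S,5S,8R)-5-[(tert-butyldimethylsilyl)oxy]-3-hydroxy-2,8-dimethyl-1-{3-[(triethylsilyl)oxy]phenyl}dec-9-yn-1-one, via O-triethylsilyl aldol 11 (not isolated)
Conditions: chiral IDPi with an open 3,3'-aryl pocket (2 mol%), toluene, −78 to −40 °C; then PPTS, MeOH, 0 °C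
Reagents that add atoms: none
Why: Proposed new method: a catalyst-controlled anti-selective Mukaiyama aldol of an aryl ethyl ketone (Z)-enolsilane with an enolisable β-silyloxy aldehyde under silylium catalysis, in which 10 silylates the chiral acid, the aldehyde is activated as an O-silyl oxocarbenium ion paired with the chiral anion, attack through an open antiperiplanar transition state (enol methyl turned away from the aldehyde chain) gives the anti adduct with the aldehyde face chosen by the catalyst (C21 S and C22 set together, the weak 1,3-bias of the β-silyloxy group being overridden), silyl transfer turns the catalyst over and mild acidic methanolysis cleaves only the secondary alkyl TES ether; the closest known reaction type is the imidodiphosphorimidate-catalysed Mukaiyama aldol of aldehyde-derived enolsilanes and silyl ketene acetals.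

**Step 7**
Reactants: 13 cis-1,2-dichloroethene; 14 propargyl alcohol
Product: 15 (Z)-5-chloropent-4-en-2-yn-1-ol
Conditions: Pd(PPh3)4 (5 mol%), CuI (10 mol%), n-BuNH2, 13 (5 equiv), Et2O, rt
Reagents that add atoms: none
Why: Sonogashira coupling in which excess dichloroethene gives mono-coupling and oxidative addition of zerovalent palladium into the C–Cl bond retains the Z geometry.

**Step 8**
Reactants: 15 (Z)-5-chloropent-4-en-2-yn-1-ol; 16 2-(triphenylphosphoranylidene)propanal
Product: 18 (2E,6Z)-7-chloro-2-methylhepta-2,6-dien-4-ynal, via ynal 17 (not isolated)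
Conditions: activated MnO2 (10 equiv), 16 (1.3 equiv), CH2Cl2, rt to 40 °C
Reagents that add atoms: none
Why: Tandem MnO2 oxidation–Wittig olefination traps the electrophilic ynal in situ with the stabilised α-methyl ylide to give the (E)-trisubstituted enal and leaves the Z-chloroalkene untouched.

**Step 9**
Reactants: 12 (2S,3S,5S,8R)-5-[(tert-butyldimethylsilyl)oxy]-3-hydroxy-2,8-dimethyl-1-{3-[(triethylsilyl)oxy]phenyl}dec-9-yn-1-one; 18 (2E,6Z)-7-chloro-2-methylhepta-2,6-dien-4-ynal
Product: 19 (1R,2R,3S,5S,8R)-5-[(tert-butyldimethylsilyl)oxy]-1-hydroxy-2,8-dimethyl-1-{3-[(triethylsilyl)oxy]phenyl}dec-9-yn-3-yl (2E,6Z)-7-chloro-2-methylhepta-2,6-dien-4-ynoate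
Conditions: SmI2 (30 mol%) pre-mixed with 18 (4 equiv), THF, −10 °C
Reagents that add atoms: none
Why: Evans–Tishchenko reaction in which the samarium-bound hemiacetal of the C21 hydroxyl and 18 delivers hydride intramolecularly to the C23 ketone through a bicyclic chair, giving the 1,3-anti carbinol (23R) and placing the acyl group only on O21, so the lactone ester bond is made without hydroxyl differentiation.

**Step 10**
Reactants: 14 propargyl alcohol
Product: 21 (Z)-3-iodo-2-methylprop-2-en-1-ol, via vinylmagnesium alkoxide 20 (not isolated)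
Conditions: MeMgBr (2.5 equiv), CuI (10 mol%), THF/Et2O, −10 °C to rt; then I2, −20 °C
Reagents that add atoms: methylmagnesium bromide, C[Mg]Br; iodine, II
Why: Copper-catalysed anti-carbomagnesiation of the propargylic alkoxide gives a chelated vinylmagnesium species whose iodinolysis places iodine cis to CH2OH, which becomes the 12Z geometry.

**Step 11**
Reactants: 21 (Z)-3-iodo-2-methylprop-2-en-1-ol
Product: 22 (Z)-3-iodo-2-methylprop-2-enal
Conditions: activated MnO2 (10 equiv), CH2Cl2, 0 °C to rt, dark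
Reagents that add atoms: none
Why: Neutral allylic oxidation with MnO2 keeps the Z-iodoalkene geometry.

**Step 12**
Reactants: 19 the C21 ester with terminal alkyne; 22 (Z)-3-iodo-2-methylprop-2-enal
Product: 23 (1R,2R,3S,5S,8R,11Z)-5-[(tert-butyldimethylsilyl)oxy]-1-hydroxy-2,8,12-trimethyl-13-oxo-1-{3-[(triethylsilyl)oxy]phenyl}tridec-11-en-9-yn-3-yl (2E,6Z)-7-chloro-2-methylhepta-2,6-dien-4-ynoate
Conditions: Pd(PPh3)2Cl2 (5 mol%), CuI (10 mol%), Et3N, 22 (1.5 equiv), THF, 0 °C to rt
Reagents that add atoms: none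
Why: Sonogashira coupling in which the vinyl iodide reacts far faster than the chloroalkene of 19 (which needs Pd(PPh3)4 and a primary amine), so only the C13–C14 bond forms, with retention of the Z geometry.

**Step 13**
Reactants: 23 the (Z)-enynal ester; 24 allenylboronic acid pinacol ester
Product: 26 (1R,2R,3S,5S,8R,11Z,13S)-5-[(tert-butyldimethylsilyl)oxy]-1,13-dihydroxy-2,8,12-trimethyl-1-{3-[(triethylsilyl)oxy]phenyl}hexadec-11-en-9,15-diyn-3-yl (2E,6Z)-7-chloro-2-methylhepta-2,6-dien-4-ynoate, via pinacol borate 25 (not isolated)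
Conditions: (S)-TRIP phosphoric acid (10 mol%), 24 (1.5 equiv), 4 Å molecular sieves, toluene, −20 °C; aqueous NaHCO3 work-up
Reagents that add atoms: none
Why: Chiral phosphoric acid-catalysed allenylboration (propargylation) through a six-membered SE2' transition state, with the acid hydrogen-bonded to the boronate oxygen, sets C11 (S) by catalyst control on the only aldehyde in the molecule; the catalyst enantiomer is assigned by analogy with aryl aldehydes.

**Step 14**
Reactants: 26 the seco chloro-enyne with terminal alkyne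
Product: 27 bis-silylated 4,8,14-triyne macrolactone
Conditions: Pd(PPh3)4 (20 mol%), CuI (40 mol%), n-BuNH2 (10 equiv), degassed benzene, 1 mM by syringe pump over 12 h, rt
Reagents that add atoms: none
Why: Intramolecular Sonogashira coupling under high dilution closes the 22-membered ring at C7–C8, because (Z)-chloroenynes are activated vinyl chlorides under Pd(PPh3)4/CuI/primary amine and the coupling retains the 6Z geometry.

**Step 15**
Reactants: 27 bis-silylated 4,8,14-triyne macrolactone
Product: 28 4,8,14-triyne macrolactone tetraol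
Conditions: HF·pyridine, pyridine, THF, 0 °C to rt
Reagents that add atoms: none
Why: Fluoride-mediated global desilylation, buffered with pyridine to suppress acyl migration among O19, O21 and O23, is done before the sensitive polyene exists.

**Step 16**
Reactants: 28 4,8,14-triyne macrolactone tetraol
Product: 29 target macrolide CNP0073615.2
Conditions: Zn dust activated with Cu(OAc)2 and AgNO3, MeOH/H2O 1:1, 30 °C, dark, argon
Reagents that add atoms: none
Why: Boland-type semi-reduction, in which activated zinc reduces only alkynes conjugated to alkenes by syn addition of two hydrogens, converts the three enyne triple bonds into the 4Z, 8Z and 14Z alkenes without touching the existing alkenes, the ester or the stereocenters.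

**Compound list**
1 | geranial, (2E)-3,7-dimethylocta-2,6-dienal | CC(C)=CCC/C(C)=C/C=O | starting material
2 | (R)-citronellal, (3R)-3,7-dimethyloct-6-enal | O=CC[C@H](C)CCC=C(C)C | intermediate
3 | (3R)-3,7-dimethylocta-1,6-dien-1-yl nonafluorobutane-1-sulfonate (E/Z mixture) | FC(F)(F)C(F)(F)C(F)(F)C(F)(F)S(=O)(=O)OC=C[C@H](C)CCC=C(C)C | intermediate
4 | (R)-3,7-dimethyloct-6-en-1-yne | C#C[C@H](C)CCC=C(C)C | intermediate
5 | 5,5-dimethyl-3-[(3R)-3-methylpent-4-yn-1-yl]-1,2,4-trioxolane (ozonide, epimers at C3) | C#C[C@H](C)CCC1OOC(C)(C)O1 | intermediate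
6 | (R)-4-methylhex-5-ynal | C#C[C@H](C)CCC=O | intermediate
7 | tert-butyldimethyl(vinyloxy)silane | C=CO[Si](C)(C)C(C)(C)C | starting material
8 | (3S,6R)-3-[(tert-butyldimethylsilyl)oxy]-6-methyloct-7-ynal | C#C[C@H](C)CC[C@H](O[Si](C)(C)C(C)(C)C)CC=O | intermediate
9 | 3'-hydroxypropiophenone | CCC(=O)c1cccc(O)c1 | starting material
10 | (Z)-triethyl[(1-{3-[(triethylsilyl)oxy]phenyl}prop-1-en-1-yl)oxy]silane | C/C=C(\O[Si](CC)(CC)CC)c1cccc(O[Si](CC)(CC)CC)c1 | intermediate
11 | (2S,3S,5S,8R)-5-[(tert-butyldimethylsilyl)oxy]-2,8-dimethyl-3-[(triethylsilyl)oxy]-1-{3-[(triethylsilyl)oxy]phenyl}dec-9-yn-1-one | C#C[C@H](C)CC[C@H](O[Si](C)(C)C(C)(C)C)C[C@@H]([C@H](C)C(=O)c1cccc(O[Si](CC)(CC)CC)c1)O[Si](CC)(CC)CC | intermediate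
12 | (2S,3S,5S,8R)-5-[(tert-butyldimethylsilyl)oxy]-3-hydroxy-2,8-dimethyl-1-{3-[(triethylsilyl)oxy]phenyl}dec-9-yn-1-one | C#C[C@H](C)CC[C@H](O[Si](C)(C)C(C)(C)C)C[C@@H]([C@H](C)C(=O)c1cccc(O[Si](CC)(CC)CC)c1)O | intermediate
13 | cis-1,2-dichloroethene | Cl/C=C\Cl | starting material
14 | propargyl alcohol | C#CCO | starting material
15 | (Z)-5-chloropent-4-en-2-yn-1-ol | OCC#C/C=C\Cl | intermediate
16 | 2-(triphenylphosphoranylidene)propanal | CC(C=O)=P(c1ccccc1)(c1ccccc1)c1ccccc1 | starting material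
17 | (Z)-5-chloropent-4-en-2-ynal | O=CC#C/C=C\Cl | intermediate
18 | (2E,6Z)-7-chloro-2-methylhepta-2,6-dien-4-ynal | O=C/C(C)=C/C#C/C=C\Cl | intermediate
19 | (1R,2R,3S,5S,8R)-5-[(tert-butyldimethylsilyl)oxy]-1-hydroxy-2,8-dimethyl-1-{3-[(triethylsilyl)oxy]phenyl}dec-9-yn-3-yl (2E,6Z)-7-chloro-2-methylhepta-2,6-dien-4-ynoate | C#C[C@H](C)CC[C@H](O[Si](C)(C)C(C)(C)C)C[C@@H]([C@H](C)[C@@H](O)c1cccc(O[Si](CC)(CC)CC)c1)OC(=O)/C(C)=C/C#C/C=C\Cl | intermediate
20 | bromomagnesium (Z)-3-(bromomagnesio)-2-methylprop-2-en-1-olate | Br[Mg]/C=C(/C)CO[Mg]Br | intermediate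
21 | (Z)-3-iodo-2-methylprop-2-en-1-ol | OC/C(C)=C\I | intermediate
22 | (Z)-3-iodo-2-methylprop-2-enal | O=C/C(C)=C\I | intermediate
23 | (1R,2R,3S,5S,8R,11Z)-5-[(tert-butyldimethylsilyl)oxy]-1-hydroxy-2,8,12-trimethyl-13-oxo-1-{3-[(triethylsilyl)oxy]phenyl}tridec-11-en-9-yn-3-yl (2E,6Z)-7-chloro-2-methylhepta-2,6-dien-4-ynoate | O=C/C(C)=C\C#C[C@H](C)CC[C@H](O[Si](C)(C)C(C)(C)C)C[C@@H]([C@H](C)[C@@H](O)c1cccc(O[Si](CC)(CC)CC)c1)OC(=O)/C(C)=C/C#C/C=C\Cl | intermediate
24 | allenylboronic acid pinacol ester | C=C=CB1OC(C)(C)C(C)(C)O1 | starting material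
25 | pinacol borate of 26 (boron on the C11 oxygen) | C#CC[C@H](OB1OC(C)(C)C(C)(C)O1)/C(C)=C\C#C[C@H](C)CC[C@H](O[Si](C)(C)C(C)(C)C)C[C@@H]([C@H](C)[C@@H](O)c1cccc(O[Si](CC)(CC)CC)c1)OC(=O)/C(C)=C/C#C/C=C\Cl | intermediate
26 | (1R,2R,3S,5S,8R,11Z,13S)-5-[(tert-butyldimethylsilyl)oxy]-1,13-dihydroxy-2,8,12-trimethyl-1-{3-[(triethylsilyl)oxy]phenyl}hexadec-11-en-9,15-diyn-3-yl (2E,6Z)-7-chloro-2-methylhepta-2,6-dien-4-ynoate | C#CC[C@H](O)/C(C)=C\C#C[C@H](C)CC[C@H](O[Si](C)(C)C(C)(C)C)C[C@@H]([C@H](C)[C@@H](O)c1cccc(O[Si](CC)(CC)CC)c1)OC(=O)/C(C)=C/C#C/C=C\Cl | intermediate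
27 | 22-membered lactone with triple bonds at C4–C5, C8–C9 and C14–C15 (2E,6Z,12Z; 11S,16R,19S,21S,22R,23R), 19-O-TBS, aryl O-TES, free 11-OH and 23-OH | C/C1=C/C#C[C@H](C)CC[C@H](O[Si](C)(C)C(C)(C)C)C[C@@H]([C@H](C)[C@@H](O)c2cccc(O[Si](CC)(CC)CC)c2)OC(=O)/C(C)=C/C#C/C=C\C#CC[C@@H]1O | intermediate
28 | desilylated 4,8,14-triyne macrolactone (2E,6Z,12Z; 11S,16R,19S,21S,22R,23R), four free hydroxyls | C/C1=C/C#C[C@H](C)CC[C@H](O)C[C@@H]([C@H](C)[C@@H](O)c2cccc(O)c2)OC(=O)/C(C)=C/C#C/C=C\C#CC[C@@H]1O | intermediate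
29 | CNP0073615.2, (3E,5Z,7Z,9Z,12S,13Z,15Z,17R,20S,22S)-12,20-dihydroxy-22-[(1R,2R)-1-hydroxy-1-(3-hydroxyphenyl)propan-2-yl]-3,13,17-trimethyl-1-oxacyclodocosa-3,5,7,9,13,15-hexaen-2-one | C/C1=C/C=C\[C@H](C)CC[C@H](O)C[C@@H]([C@H](C)[C@@H](O)c2cccc(O)c2)OC(=O)/C(C)=C/C=C\C=C/C=C\C[C@@H]1O | target

**Step count**
Total steps: 16. Longest linear sequence: 11 (steps 1, 2, 3, 4, 6, 9, 12, 13, 14, 15, 16).

**Three steps most likely to fail**

Step 6 (the proposed new aldol). The syn/anti ratio of a ketone-derived (Z)-enolsilane in the confined ion pair, and the 1,3-syn sense against the β-silyloxy stereocenter, are untested. The fallback uses known chemistry and sets out from 8. An L-proline-catalysed cross-aldol of 8 (acceptor, β-branched) with propanal added slowly (DMF, 4 °C) gives the anti aldol (2S,3S,5S,8R)-5-[(tert-butyldimethylsilyl)oxy]-3-hydroxy-2,8-dimethyldec-9-ynal F1 under catalyst control. 3-Bromophenol is silylated (TESCl, imidazole) to (3-bromophenoxy)triethylsilane F2 and converted with Mg turnings into {3-[(triethylsilyl)oxy]phenyl}magnesium bromide F3. Addition of F3 (2.5 equiv) to F1 gives the diol (2S,3S,5S,8R)-5-[(tert-butyldimethylsilyl)oxy]-2,8-dimethyl-1-{3-[(triethylsilyl)oxy]phenyl}dec-9-yne-1,3-diol F4 as a C1 epimer mixture, which does not matter. MnO2 oxidises only the benzylic alcohol of F4, and the route is rejoined at 12.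

Step 14 (macrocyclic Sonogashira on a vinyl chloride). Risks are oligomerisation, alkyne homocoupling and cycloisomerisation of the (Z)-enynol. The fallback moves the ring closure to the ester bond and sets out from 12. Sonogashira coupling of 12 with 22 (Pd(PPh3)2Cl2, CuI, Et3N) gives (2Z,6R,9S,11S,12S)-9-[(tert-butyldimethylsilyl)oxy]-11-hydroxy-2,6,12-trimethyl-13-oxo-13-{3-[(triethylsilyl)oxy]phenyl}tridec-2-en-4-ynal F5. Allenylboration of F5 with 24 and (S)-TRIP phosphoric acid gives the pinacol borate of the C11 carbinol F6 and, after work-up, (2S,3S,5S,8R,11Z,13S)-5-[(tert-butyldimethylsilyl)oxy]-3,13-dihydroxy-2,8,12-trimethyl-1-{3-[(triethylsilyl)oxy]phenyl}hexadec-11-en-9,15-diyn-1-one F7. F7 has no halide, so its terminal alkyne couples intermolecularly with excess 18 (Pd(PPh3)4, CuI, iPr2NH) to give the open-chain C1 aldehyde / C21 hydroxy / C23 ketone seco compound F8. An intramolecular Evans–Tishchenko reaction of F8 (SmI2, dilute THF, −10 °C) forms the lactone and the 23R carbinol together; the C11 hydroxyl has no ketone in reach and stays free. This rejoins the route at 27. Macrocyclic Evans–Tishchenko closure is much less documented than the intermolecular reaction used in step 9.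

Step 16 (triple semi-reduction to a sensitive all-cis tetraenoate). Risks are incomplete or over-reduction and electrocyclisation or isomerisation of the product. The fallback sets out from 27 and swaps the order and mechanism of the last two operations. Heterogeneous syn-hydrogenation of the silylated, less polar macrocycle (H2, Pd on CaCO3 poisoned with Pb(OAc)2, quinoline, EtOAc, 0 °C, monitored to 3 equiv uptake) gives the bis-silylated (2E,4Z,6Z,8Z,12Z,14Z)-macrolactone F9, which can be purified as a silyl ether. HF·pyridine/pyridine on F9 then gives 29 directly.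

**Further compounds**
F1 | step 6 | (2S,3S,5S,8R)-5-[(tert-butyldimethylsilyl)oxy]-3-hydroxy-2,8-dimethyldec-9-ynal | C#C[C@H](C)CC[C@H](O[Si](C)(C)C(C)(C)C)C[C@@H]([C@H](C)C=O)O
F2 | step 6 | (3-bromophenoxy)triethylsilane | CC[Si](CC)(CC)Oc1cccc(Br)c1
F3 | step 6 | {3-[(triethylsilyl)oxy]phenyl}magnesium bromide | CC[Si](CC)(CC)Oc1cccc([Mg]Br)c1
F4 | step 6 | (2S,3S,5S,8R)-5-[(tert-butyldimethylsilyl)oxy]-2,8-dimethyl-1-{3-[(triethylsilyl)oxy]phenyl}dec-9-yne-1,3-diol (C1 epimers) | C#C[C@H](C)CC[C@H](O[Si](C)(C)C(C)(C)C)C[C@@H]([C@H](C)C(O)c1cccc(O[Si](CC)(CC)CC)c1)O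
F5 | step 14 | (2Z,6R,9S,11S,12S)-9-[(tert-butyldimethylsilyl)oxy]-11-hydroxy-2,6,12-trimethyl-13-oxo-13-{3-[(triethylsilyl)oxy]phenyl}tridec-2-en-4-ynal | O=C/C(C)=C\C#C[C@H](C)CC[C@H](O[Si](C)(C)C(C)(C)C)C[C@@H]([C@H](C)C(=O)c1cccc(O[Si](CC)(CC)CC)c1)O
F6 | step 14 | pinacol borate of F7 (boron on the C11 oxygen) | C#CC[C@H](OB1OC(C)(C)C(C)(C)O1)/C(C)=C\C#C[C@H](C)CC[C@H](O[Si](C)(C)C(C)(C)C)C[C@@H]([C@H](C)C(=O)c1cccc(O[Si](CC)(CC)CC)c1)O
F7 | step 14 | (2S,3S,5S,8R,11Z,13S)-5-[(tert-butyldimethylsilyl)oxy]-3,13-dihydroxy-2,8,12-trimethyl-1-{3-[(triethylsilyl)oxy]phenyl}hexadec-11-en-9,15-diyn-1-one | C#CC[C@H](O)/C(C)=C\C#C[C@H](C)CC[C@H](O[Si](C)(C)C(C)(C)C)C[C@@H]([C@H](C)C(=O)c1cccc(O[Si](CC)(CC)CC)c1)O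
F8 | step 14 | seco aldehyde: F7 bearing the (1Z,5E)-5-methyl-6-oxohexa-1,5-dien-3-yn-1-yl unit on its terminal alkyne carbon | O=C/C(C)=C/C#C/C=C\C#CC[C@H](O)/C(C)=C\C#C[C@H](C)CC[C@H](O[Si](C)(C)C(C)(C)C)C[C@@H]([C@H](C)C(=O)c1cccc(O[Si](CC)(CC)CC)c1)O
F9 | step 16 | 19-O-TBS, aryl O-TES ether of the target (2E,4Z,6Z,8Z,12Z,14Z; 11S,16R,19S,21S,22R,23R) | C/C1=C/C=C\[C@H](C)CC[C@H](O[Si](C)(C)C(C)(C)C)C[C@@H]([C@H](C)[C@@H](O)c2cccc(O[Si](CC)(CC)CC)c2)OC(=O)/C(C)=C/C=C\C=C/C=C\C[C@@H]1O
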